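## Analysis of the target

The target (15) is a hexasubstituted benzene. The central ring carries methoxy groups at C2, C3, C5 and C6 and two indol-3-yl groups para to each other at C1 and C4. One indole is unsubstituted; the other carries a 3-methylbut-2-enyl (prenyl) group at C5.

There is no stereocentre. The two aryl–indole axes raise no stereochemical question, because each is flanked on the central ring by two identical methoxy groups.

The sensitive parts are:
- the prenyl alkene (protic and Lewis acids, electrophilic halogen, hydrogenation, metal hydrides that shift the double bond);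
- the two N–H indoles with free C2 positions (acid, oxidants);
- the tetraoxygenated ring, which is easily oxidised to the quinone.

The difficulty is threefold. Two almost identical indoles must be placed on a symmetrical core, so the core has to be desymmetrised. Each aryl–indole bond is doubly ortho-substituted. The prenyl group must end up at C5 only, without passing through acid.

The strategy rests on the substitution pattern of the prenylated indole: hydrogen at C2, the central ring at C3, and the prenyl group on C5, which is para to C7a and thus to N1. Cutting N1–C2 and C3–C3a turns this indole into an o-iodoaniline with the prenyl group para to nitrogen and a two-carbon alkyne on the core. A trimethylsilyl group on the carbon that becomes C2 steers the insertion and is later exchanged for hydrogen. The same cut applies to the unsubstituted indole, so both heterocycles come from one reaction type run twice on a symmetrical bis-alkyne.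

## Retrosynthetic reasoning

**15 from 14.** The two C2–H bonds of the indoles are traced back to C2–Si bonds. Silicon is the control element of the annulation and is removed at the end by fluoride-induced protodesilylation. This is a basic operation that leaves the prenyl alkene, the methyl ethers and the N–H groups alone, so no acid is needed anywhere after the alkene is in place.

**14 from 7 and 13.** The prenylated indole is cut at N1–C2 and C3–C3a. These two bonds are chosen because the aniline fragment 13 then fixes the prenyl group at C5 through a simple para relation, and the alkyne partner 7 already sits on the core. A cut at the C3–aryl bond would instead require a cross-coupling at a carbon between two methoxy groups, plus protection of nitrogen. The forward reaction must insert the alkyne with the silyl group next to nitrogen. The prenylated partner is introduced in this second annulation so that the alkene passes through only two steps.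

**13 from 12, and 12 from 8 and 9.** The C–I bond ortho to the amino group is cut. The amino group directs electrophilic iodination to this position because the para position is occupied. The aryl–CH2 bond is then cut to the aryl Grignard reagent 10 and prenyl bromide 9. The two silyl groups on the nitrogen of 8 mask the N–H bonds during Grignard formation and fall off from 11 on work-up.

**7 from 5 and 6.** The unsubstituted indole is cut in the same way. Compound 5 is symmetrical, so the two alkynes are equivalent. The desymmetrisation is achieved by using 5 in excess and the cheap aniline 6 as the limiting partner. Unreacted 5 is recovered.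

**5 from 3 and 4, and 3 from 1.** The two aryl–alkynyl bonds are cut to the diiodide 3 and two molecules of 4. The two C–I bonds of 3 are placed through the dilithio compound 2, because each ring hydrogen of 1 lies between two methoxy groups and is removed by directed ortho-metalation. The four methoxy groups are bought with 1, and no oxidising halogenation is applied to the electron-rich ring.

## Alternatives that were turned down

**Alternative 1:** The benzene ring of the unsubstituted indole is taken apart at C3a–C7a, C4–C5 and C6–C7.
- Key step: the precursor is the racemic diyne A2. It holds a terminal ynamide and a tertiary propargylic alcohol on one CH2–N unit, and its carbinol carbon already carries the central ring with the prenylated, N-silylated indole. RhCl(PPh3)3 would join its two alkynes with acetylene A3 to give the racemic indolin-3-ol A1. Dehydration across C2–C3, removal of the sulfonyl group and removal of the N-silyl group would follow.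
- For: the tether dictates the connectivity, so there is no insertion regiochemistry to control. On this point it is stronger than the chosen route. The conditions are neutral.
- Against: the carbinol carbon of A2 bears an ethynyl group, an aminomethyl group and a di-ortho-methoxy aryl group, so a nucleophile must be added to a very hindered aryl ketone. A2 also contains a fragile terminal N-ethynyl sulfonamide. The cross-cyclotrimerisation with the gaseous partner A3 competes with self-condensation of A2. Three steps remain after A1.
- Comparison: all this effort builds the indole without substituents, for which the chosen route simply buys 6. The prenylated indole would still have to be made beforehand by other chemistry. The chosen route gives up the built-in regiocontrol but reaches its precursor 7 in three steps, makes both indoles by one reaction type and needs no protecting group on nitrogen.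

**Alternative 2:** The central ring is cut at the two bonds between the indole-bearing carbons and the neighbouring carbonyl carbons, which leads to two indol-3-ylpyruvate units.
- Key step: the two units are tied to an ortho-dihydroxyarene template as the mixed diester A5. LiN(SiMe3)2 forms the bis-enolate, each benzylic carbon attacks the aryl ester carbonyl of the other arm, and the dihydroxyquinone A4 results.
- For: it follows the likely biogenesis. It forms the central ring and both hindered aryl–indole junctions without any metal-mediated bond formation at a di-ortho-substituted carbon. In that respect it is stronger than a route that must push palladium onto a crowded alkyne.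
- Against: two different, enolisable α-keto acids must be loaded onto one template one after the other. Acyl scrambling would lead to the two symmetrical quinones beside A4. The bis-enolate has other outlets, such as aldol attack on a ketone carbonyl. After A4 the quinone must be reduced, four hydroxyl groups must be methylated (two of them on an air-sensitive hydroquinone), and two N-protecting groups must be removed. The prenylated indolylpyruvate needs its own synthesis.
- Comparison: the chosen route buys the tetraoxygenated ring ready-made as 1 and has one step after its key step, where this alternative has about five.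

**Alternative 3:** The prenylated indole is cut at C3a–C7a and C4–C5, so that its benzene ring comes from a furan and a vinyl group.
- Key step: the racemic precursor A7 is a tert-butyl carbamate whose nitrogen carries a 5-prenylfuran-2-yl group and a 2-hydroxybut-3-enyl chain. The carbinol carbon bears the central ring with the other indole N-silylated. Heating to about 180 °C would bring about the intramolecular Diels–Alder reaction, opening of the oxygen bridge, loss of two molecules of water and thermal loss of the carbamate. The product is A6, the target with a triisopropylsilyl group on the nitrogen of the unsubstituted indole, and fluoride would finish.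
- For: the furan dictates the prenyl position, and no electrophilic substitution is run on a prenylated ring. On this point it is stronger than the chosen route, whose iodination of 12 must discriminate between ring and alkene. One thermal operation forms both rings, and no transition metal meets the alkene.
- Against: A7 combines an unstable 2-amidofuran with a tertiary allylic alcohol on a di-ortho-substituted aryl ring. The amidofuran needs Curtius chemistry on a furan acid that must first be prenylated. The alcohol is reached only by adding a vinyl metal to a hindered α-amino aryl ketone. At 180 °C the alcohol may eliminate or ionise before the cycloaddition. The unactivated monosubstituted alkene is a poor dienophile. The prenyl group, allylic to a furan, is exposed to ene-type shifts.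
- Comparison: A7 would take roughly twice as many steps as 7 and 13 together. The chosen route keeps the unambiguous prenyl position (fixed by the para relation in 13) and pays for its brevity with the regiochemical question of the alkyne insertion.

Key step: step 6

## Route

Remark on the chemistry: compound 8, the N,N-disilylated form of 4-bromoaniline, is taken as a purchasable reagent. The target has no stereocentre and no stereogenic double bond, so names and SMILES carry no descriptors.

Step 1
Reactants: 1 1,2,4,5-tetramethoxybenzene
Product: 3 1,4-diiodo-2,3,5,6-tetramethoxybenzene, via 1,4-dilithio-2,3,5,6-tetramethoxybenzene 2 (not isolated)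
Conditions: n-BuLi (2.6 equiv), TMEDA (2.6 equiv), Et2O, 0 °C → rt; then I2 (3 equiv) in THF, –78 °C → rt; aq. Na2S2O3
Reagents that add atoms: n-butyllithium, CCCC[Li] (lithium of 2 only); iodine, [I][I]
Why: Double directed ortho-metalation: each ring hydrogen of 1 lies between two methoxy groups, so n-BuLi/TMEDA should remove both to give 2, and iodine traps both C–Li bonds. The non-oxidising lithiation route avoids electrophilic iodination conditions that would push the electron-rich ring toward the quinone.

Step 2
Reactants: 3 1,4-diiodo-2,3,5,6-tetramethoxybenzene; 4 ethynyltrimethylsilane (3 equiv)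
Product: 5 1,4-bis[(trimethylsilyl)ethynyl]-2,3,5,6-tetramethoxybenzene
Conditions: PdCl2(PPh3)2 (5 mol%), CuI (10 mol%), Et3N/THF 1:1, 60 °C, sealed vessel
Reagents that add atoms: none
Why: Twofold Sonogashira coupling; aryl iodides undergo oxidative addition even when electron-rich and flanked by two methoxy groups, and the slim alkynyl group transfers easily to the crowded carbon. The silyl cap prevents further coupling at the alkyne terminus.

Step 3
Reactants: 5 1,4-bis[(trimethylsilyl)ethynyl]-2,3,5,6-tetramethoxybenzene (3 equiv); 6 2-iodoaniline (1 equiv)
Product: 7 3-{2,3,5,6-tetramethoxy-4-[(trimethylsilyl)ethynyl]phenyl}-2-(trimethylsilyl)-1H-indole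
Conditions: Pd(OAc)2 (5 mol%), LiCl (1 equiv), Na2CO3 (3 equiv), DMF, 100 °C; excess 5 recovered by chromatography
Reagents that add atoms: none
Why: Larock heteroannulation on one of the two equivalent silyl alkynes; the excess of 5, usual for this reaction, should hold back the second annulation statistically. The insertion is expected to place silicon at C2 and the core at C3, as argued for step 6.

Step 4
Reactants: 8 4-bromo-N,N-bis(trimethylsilyl)aniline; 9 1-bromo-3-methylbut-2-ene (prenyl bromide, 1.2 equiv)
Product: 12 4-(3-methylbut-2-enyl)aniline, via aryl Grignard reagent 10 (not isolated), via N,N-bis(trimethylsilyl)-4-prenylaniline 11 (not isolated)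
Conditions: Mg, THF, reflux; then CuI (10 mol%), 9, THF, –20 °C → rt; then MeOH, HCl (cat.), rt; aq. NaHCO3
Reagents that add atoms: magnesium, [Mg] (in 10 only)
Why: Grignard formation from the N-masked aryl bromide, then copper-catalysed allylic substitution at the primary carbon of 9; attack at the other allyl terminus would have to build a quaternary benzylic carbon, so the linear prenyl arene 11 should dominate. Methanolysis of the two N–Si bonds then frees the aniline without strong acid.

Step 5
Reactants: 12 4-(3-methylbut-2-enyl)aniline
Product: 13 2-iodo-4-(3-methylbut-2-enyl)aniline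
Conditions: I2 (1.0 equiv), NaHCO3 (1.5 equiv), CH2Cl2/H2O, 0 °C → rt, dark
Reagents that add atoms: iodine, [I][I]
Why: Electrophilic aromatic iodination; the amino group is the strongest activator and its para position is blocked, so iodine should enter ortho, and one equivalent limits the reaction to monoiodination. The aniline ring is far more nucleophilic toward the mild electrophile I2 than the isolated trisubstituted alkene.

Step 6
Reactants: 7 3-{2,3,5,6-tetramethoxy-4-[(trimethylsilyl)ethynyl]phenyl}-2-(trimethylsilyl)-1H-indole (1 equiv); 13 2-iodo-4-(3-methylbut-2-enyl)aniline (1.5 equiv)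
Product: 14 5-(3-methylbut-2-enyl)-3-{2,3,5,6-tetramethoxy-4-[2-(trimethylsilyl)-1H-indol-3-yl]phenyl}-2-(trimethylsilyl)-1H-indole
Conditions: Pd(OAc)2 (10 mol%), LiCl (1 equiv), Na2CO3 (3 equiv), DMF, 100 °C, argon
Reagents that add atoms: none
Why: Pd(OAc)2 is reduced in the flask to zerovalent palladium, which inserts into the C–I bond of 13; the alkyne of 7 then coordinates and undergoes syn-carbopalladation, the aryl group adding to the alkyne carbon that carries the tetramethoxyphenyl ring (new C3–C3a bond) and palladium ending on the silyl-bearing carbon. The aniline nitrogen displaces halide on palladium to give a six-membered azapalladacycle, carbonate removes the N–H proton, and C–N reductive elimination forms N1–C2 and returns zerovalent palladium. The pyrrole ring is thus closed as a five-membered ring by reductive elimination from a six-membered palladacycle, in a formal [3+2] annulation of the C–C–N unit of the aniline with the alkyne. The closest known reaction is the Larock indole synthesis of o-iodoanilines with aryl(trimethylsilyl)acetylenes, which gives 3-aryl-2-silylindoles. No stereocentre is formed. The step needs regioselective insertion: the trimethylsilyl group, with its bulk and its long C–Si bond, prefers the carbon next to palladium, where it avoids the incoming aryl group, so that silicon appears at C2 and the core at C3. It also needs chemoselectivity: the trisubstituted, unactivated prenyl alkene inserts far more slowly than an alkyne, and with carbonate and no fluoride the C2–Si bond and the free N–H of the indole already present in 7 should stay intact. The prenyl group sits para to nitrogen in 13 and is therefore delivered to C5 without any choice being made in this step.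

Step 7
Reactants: 14 5-(3-methylbut-2-enyl)-3-{2,3,5,6-tetramethoxy-4-[2-(trimethylsilyl)-1H-indol-3-yl]phenyl}-2-(trimethylsilyl)-1H-indole
Product: 15 3-[4-(1H-indol-3-yl)-2,3,5,6-tetramethoxyphenyl]-5-(3-methylbut-2-enyl)-1H-indole
Conditions: Bu4NF·3H2O (6 equiv), THF, 65 °C
Reagents that add atoms: none
Why: Fluoride-induced protodesilylation: fluoride attacks silicon at each indole C2, the C–Si bond breaks and water supplies the proton, so both silyl groups should leave in one operation. The basic, non-electrophilic conditions spare the prenyl alkene, the methyl ethers and the indole N–H groups.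

## Compound list

1 | 1,2,4,5-tetramethoxybenzene | COc1cc(OC)c(OC)cc1OC | starting material
2 | 1,4-dilithio-2,3,5,6-tetramethoxybenzene | [Li]c1c(OC)c(OC)c([Li])c(OC)c1OC | intermediate (not isolated)
3 | 1,4-diiodo-2,3,5,6-tetramethoxybenzene | COc1c(I)c(OC)c(OC)c(I)c1OC | intermediate
4 | ethynyltrimethylsilane | C#C[Si](C)(C)C | starting material
5 | 1,4-bis[(trimethylsilyl)ethynyl]-2,3,5,6-tetramethoxybenzene | COc1c(C#C[Si](C)(C)C)c(OC)c(OC)c(C#C[Si](C)(C)C)c1OC | intermediate
6 | 2-iodoaniline | Nc1ccccc1I | starting material
7 | 3-{2,3,5,6-tetramethoxy-4-[(trimethylsilyl)ethynyl]phenyl}-2-(trimethylsilyl)-1H-indole | C[Si](C)(C)C#Cc1c(OC)c(OC)c(-c2c([Si](C)(C)C)[nH]c3ccccc23)c(OC)c1OC | intermediate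
8 | 4-bromo-N,N-bis(trimethylsilyl)aniline | C[Si](C)(C)N(c1ccc(Br)cc1)[Si](C)(C)C | starting material
9 | 1-bromo-3-methylbut-2-ene (prenyl bromide) | CC(C)=CCBr | starting material
10 | {4-[bis(trimethylsilyl)amino]phenyl}magnesium bromide | C[Si](C)(C)N(c1ccc([Mg]Br)cc1)[Si](C)(C)C | intermediate (not isolated)
11 | 4-(3-methylbut-2-enyl)-N,N-bis(trimethylsilyl)aniline | C[Si](C)(C)N(c1ccc(CC=C(C)C)cc1)[Si](C)(C)C | intermediate (not isolated)
12 | 4-(3-methylbut-2-enyl)aniline | Nc1ccc(CC=C(C)C)cc1 | intermediate
13 | 2-iodo-4-(3-methylbut-2-enyl)aniline | Nc1ccc(CC=C(C)C)cc1I | intermediate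
14 | 5-(3-methylbut-2-enyl)-3-{2,3,5,6-tetramethoxy-4-[2-(trimethylsilyl)-1H-indol-3-yl]phenyl}-2-(trimethylsilyl)-1H-indole | COc1c(OC)c(-c2c([Si](C)(C)C)[nH]c3ccc(CC=C(C)C)cc23)c(OC)c(OC)c1-c1c([Si](C)(C)C)[nH]c2ccccc12 | intermediate
15 | 3-[4-(1H-indol-3-yl)-2,3,5,6-tetramethoxyphenyl]-5-(3-methylbut-2-enyl)-1H-indole | COc1c(OC)c(-c2c[nH]c3ccc(CC=C(C)C)cc23)c(OC)c(OC)c1-c1c[nH]c2ccccc12 | target

## Step count and least certain steps

Total: 7 steps. Longest linear sequence: 5 steps (steps 1, 2, 3, 6, 7, from 1 to 15). The aniline branch (steps 4 and 5) joins at step 6.

**Step 6 (key step).**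
- Risk: the alkyne may insert in the opposite sense. The carbon that must receive the migrating aryl group carries a di-ortho-methoxy aryl ring, and a methoxy oxygen could hold palladium on that carbon. Carbopalladation of the crowded alkyne may also be slow, so that catalyst decay and hydrodeiodination of 13 take over. Carbonate could remove the alkynyl silyl group first and open a copper-free alkynylation path to the wrong indole connectivity.
- Fallback: it sets out from 7 and returns at 15. K2CO3 in MeOH at rt removes only the alkynyl silyl group to give 3-(4-ethynyl-2,3,5,6-tetramethoxyphenyl)-2-(trimethylsilyl)-1H-indole F1. Hydroboration of the terminal alkyne with dicyclohexylborane and oxidation with NaBO3 gives [2,3,5,6-tetramethoxy-4-(2-trimethylsilyl-1H-indol-3-yl)phenyl]acetaldehyde F2. F2 and 13 are heated with Pd(OAc)2 and DABCO in DMF at 85 °C. Condensation gives the enamine, and an intramolecular Heck-type arylation of its β-carbon forms the same C3–C3a bond. The carbon skeleton of the aldehyde fixes the regiochemistry. The product is 3-[4-(2-trimethylsilyl-1H-indol-3-yl)-2,3,5,6-tetramethoxyphenyl]-5-(3-methylbut-2-enyl)-1H-indole F3, which Bu4NF converts into 15 as in step 7.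

**Step 3.**
- Risk: the second alkyne reacts as well and the doubly annulated, symmetrical product forms. Separation of 7 from recovered 5 may also be laborious. The regiochemical question of step 6 applies here too.
- Fallback: a non-statistical sequence that sets out from 1 and returns at 7. Monolithiation of 1 (n-BuLi, 1.05 equiv, THF, 0 °C) and iodine give 1-iodo-2,3,5,6-tetramethoxybenzene F4. Sonogashira coupling with 4 gives trimethyl[(2,3,5,6-tetramethoxyphenyl)ethynyl]silane F5. Larock annulation with 6 gives 3-(2,3,5,6-tetramethoxyphenyl)-2-(trimethylsilyl)-1H-indole F6. Double deprotonation (n-BuLi, 2.2 equiv, TMEDA; first N–H, then the ring hydrogen between two methoxy groups) and 1,2-diiodoethane give 3-(4-iodo-2,3,5,6-tetramethoxyphenyl)-2-(trimethylsilyl)-1H-indole F7. A second Sonogashira coupling with 4 gives 7.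

**Step 5.**
- Risk: iodine may add across the prenyl alkene in the aqueous medium (iodohydrin formation), a second iodine may enter at the other ortho position, or the aniline may be oxidised.
- Fallback: the halogenation of a prenylated ring is avoided altogether; steps 4 and 5 are then not needed. It sets out from 7 and returns at 14. Larock annulation of 7 with purchased 4-bromo-2-iodoaniline (oxidative addition at C–I only, conditions of step 6) gives 5-bromo-3-{2,3,5,6-tetramethoxy-4-[2-(trimethylsilyl)-1H-indol-3-yl]phenyl}-2-(trimethylsilyl)-1H-indole F8. Stille coupling of F8 with tributyl(3-methylbut-2-enyl)stannane (Pd(PPh3)4, DMF, 100 °C) places the prenyl group at C5 and gives 14.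

**Step 7.**
- Risk: desilylation may stall after one silyl group or not start. Fluoride first deprotonates N–H, and each silicon sits between that nitrogen and a perpendicular, di-ortho-substituted aryl ring.
- Fallback: the C–Si bonds are activated through the nitrogen atoms. It sets out from 14 and returns at 15. Boc2O and DMAP in MeCN give di-tert-butyl 5-(3-methylbut-2-enyl)-2,2'-bis(trimethylsilyl)-3,3'-(2,3,5,6-tetramethoxy-1,4-phenylene)bis(indole-1-carboxylate) F9. Its carbamate groups stabilise the C2 carbanion that leaves silicon, so Bu4NF in THF at rt should give the desilylated bis-carbamate di-tert-butyl 5-(3-methylbut-2-enyl)-3,3'-(2,3,5,6-tetramethoxy-1,4-phenylene)bis(indole-1-carboxylate) F10. NaOMe in MeOH at rt removes both carbamates to give 15.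

**Step 1.**
- Risk: the second lithiation may be incomplete, so that mono- and diiodide form together. Excess iodine may oxidise the electron-rich ring.
- Fallback: it sets out from 1 and returns at 5. Electrophilic dibromination (Br2, 2.1 equiv, CH2Cl2, 0 °C) gives 1,4-dibromo-2,3,5,6-tetramethoxybenzene F11. F11 is coupled with 4 under conditions for hindered, electron-rich aryl bromides (PdCl2(PhCN)2, P(t-Bu)3, CuI, i-Pr2NH, dioxane, 60 °C) to give 5.

## Further compounds

F1 | step 6 | 3-(4-ethynyl-2,3,5,6-tetramethoxyphenyl)-2-(trimethylsilyl)-1H-indole | C#Cc1c(OC)c(OC)c(-c2c([Si](C)(C)C)[nH]c3ccccc23)c(OC)c1OC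
F2 | step 6 | [2,3,5,6-tetramethoxy-4-(2-trimethylsilyl-1H-indol-3-yl)phenyl]acetaldehyde | O=CCc1c(OC)c(OC)c(-c2c([Si](C)(C)C)[nH]c3ccccc23)c(OC)c1OC
F3 | step 6 | 3-[4-(2-trimethylsilyl-1H-indol-3-yl)-2,3,5,6-tetramethoxyphenyl]-5-(3-methylbut-2-enyl)-1H-indole | COc1c(OC)c(-c2c[nH]c3ccc(CC=C(C)C)cc23)c(OC)c(OC)c1-c1c([Si](C)(C)C)[nH]c2ccccc12
F4 | step 3 | 1-iodo-2,3,5,6-tetramethoxybenzene | COc1cc(OC)c(OC)c(I)c1OC
F5 | step 3 | trimethyl[(2,3,5,6-tetramethoxyphenyl)ethynyl]silane | COc1cc(OC)c(OC)c(C#C[Si](C)(C)C)c1OC
F6 | step 3 | 3-(2,3,5,6-tetramethoxyphenyl)-2-(trimethylsilyl)-1H-indole | COc1cc(OC)c(OC)c(-c2c([Si](C)(C)C)[nH]c3ccccc23)c1OC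
F7 | step 3 | 3-(4-iodo-2,3,5,6-tetramethoxyphenyl)-2-(trimethylsilyl)-1H-indole | COc1c(I)c(OC)c(OC)c(-c2c([Si](C)(C)C)[nH]c3ccccc23)c1OC
F8 | step 5 | 5-bromo-3-{2,3,5,6-tetramethoxy-4-[2-(trimethylsilyl)-1H-indol-3-yl]phenyl}-2-(trimethylsilyl)-1H-indole | COc1c(OC)c(-c2c([Si](C)(C)C)[nH]c3ccc(Br)cc23)c(OC)c(OC)c1-c1c([Si](C)(C)C)[nH]c2ccccc12
F9 | step 7 | di-tert-butyl 5-(3-methylbut-2-enyl)-2,2'-bis(trimethylsilyl)-3,3'-(2,3,5,6-tetramethoxy-1,4-phenylene)bis(indole-1-carboxylate) | COc1c(OC)c(-c2c([Si](C)(C)C)n(C(=O)OC(C)(C)C)c3ccc(CC=C(C)C)cc23)c(OC)c(OC)c1-c1c([Si](C)(C)C)n(C(=O)OC(C)(C)C)c2ccccc12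
F10 | step 7 | di-tert-butyl 5-(3-methylbut-2-enyl)-3,3'-(2,3,5,6-tetramethoxy-1,4-phenylene)bis(indole-1-carboxylate) | COc1c(OC)c(-c2cn(C(=O)OC(C)(C)C)c3ccc(CC=C(C)C)cc23)c(OC)c(OC)c1-c1cn(C(=O)OC(C)(C)C)c2ccccc12
F11 | step 1 | 1,4-dibromo-2,3,5,6-tetramethoxybenzene | COc1c(Br)c(OC)c(OC)c(Br)c1OC
A1 | alternative 1 | racemic 3-{2,3,5,6-tetramethoxy-4-[5-(3-methylbut-2-enyl)-1-(triisopropylsilyl)indol-3-yl]phenyl}-1-tosylindolin-3-ol | OC1(CN(S(=O)(=O)c2ccc(C)cc2)c2ccccc12)c1c(OC)c(OC)c(-c2cn([Si](C(C)C)(C(C)C)C(C)C)c3ccc(CC=C(C)C)cc23)c(OC)c1OC
A2 | alternative 1 | racemic N-ethynyl-N-(2-hydroxy-2-{2,3,5,6-tetramethoxy-4-[5-(3-methylbut-2-enyl)-1-(triisopropylsilyl)indol-3-yl]phenyl}but-3-ynyl)-4-methylbenzenesulfonamide | OC(C#C)(CN(C#C)S(=O)(=O)c1ccc(C)cc1)c1c(OC)c(OC)c(-c2cn([Si](C(C)C)(C(C)C)C(C)C)c3ccc(CC=C(C)C)cc23)c(OC)c1OC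
A3 | alternative 1 | acetylene | C#C
A4 | alternative 2 | 2,5-dihydroxy-3-{5-(3-methylbut-2-enyl)-1-[2-(trimethylsilyl)ethoxymethyl]indol-3-yl}-6-{1-[2-(trimethylsilyl)ethoxymethyl]indol-3-yl}-1,4-benzoquinone | O=C1C(O)=C(c2cn(COCC[Si](C)(C)C)c3ccc(CC=C(C)C)cc23)C(=O)C(O)=C1c1cn(COCC[Si](C)(C)C)c2ccccc12
A5 | alternative 2 | 1,2-phenylene mixed diester of the two N-[2-(trimethylsilyl)ethoxymethyl]indol-3-ylpyruvic acids (one 5-prenylated) | O=C(Cc1cn(COCC[Si](C)(C)C)c2ccc(CC=C(C)C)cc12)C(=O)Oc1ccccc1OC(=O)C(=O)Cc1cn(COCC[Si](C)(C)C)c2ccccc12
A6 | alternative 3 | 3-{2,3,5,6-tetramethoxy-4-[1-(triisopropylsilyl)indol-3-yl]phenyl}-5-(3-methylbut-2-enyl)-1H-indole | COc1c(OC)c(-c2c[nH]c3ccc(CC=C(C)C)cc23)c(OC)c(OC)c1-c1cn([Si](C(C)C)(C(C)C)C(C)C)c2ccccc12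
A7 | alternative 3 | racemic tert-butyl N-(2-hydroxy-2-{2,3,5,6-tetramethoxy-4-[1-(triisopropylsilyl)indol-3-yl]phenyl}but-3-enyl)-N-[5-(3-methylbut-2-enyl)furan-2-yl]carbamate | CC(C)(C)OC(=O)N(CC(O)(C=C)c1c(OC)c(OC)c(-c2cn([Si](C(C)C)(C(C)C)C(C)C)c3ccccc23)c(OC)c1OC)c1ccc(CC=C(C)C)o1
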